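**Plan**

1. The first cut is the bond between the bridging CH2 and chromene C6, with the CH2 kept on pyranone C3 as a Mannich base. The second opens the pyran ring of the chromene (C4–C4a and O1–C2) back to prenal and a phenol whose C5 oxygen is protected.
2. The benzene ring (C4a, C5, C6, C7, C8, C8a), with the acyl group on C8 and oxygens on C5, C7 and C8a, is a cyclised tetraketide. Cutting C8–C7 and exchanging that carbon for oxygen gives a 6-(2-oxoalkyl)-2-pyranone whose single 4-oxygen is the C5 oxygen, para to the acyl group and the only oxygen that has to be kept apart from the other two.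
3. The last cut is the bond between the pyranone-bound CH2 and the acyl carbon, giving 4-hydroxy-6-methyl-2-pyranone and (S)-2-methylbutanoic acid.
4. Forward order: side-chain acylation, O4 protection, pyranone-to-benzene ring exchange (benzene ring), prenal annulation (pyran ring), deprotection, then CH2 union with separately built 6-ethyl-4-hydroxy-5-methyl-2-pyranone.
5. The one stereocentre (S, α to the aryl ketone) comes from (S)-2-methylbutanoic acid and is never a reacting centre.

Key step: step 4

Assumption: tautomerically mobile compounds (the 4-hydroxy-2-pyranones, diketone 17, Mannich base 20) are drawn as one neutral tautomer; 17 is racemic at C4, a centre that disappears on lactonisation.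

**Route**

Step 1
Reactants: 1 (2S)-2-methylbutanoic acid
Product: 3 (2S)-N-methoxy-N,2-dimethylbutanamide, via acyl imidazole 2 (not isolated)
Conditions: CDI (1.1 equiv), CH2Cl2, 0 °C to rt; then MeNHOMe·HCl (1.2 equiv), rt
Reagents that add atoms: N,O-dimethylhydroxylamine hydrochloride, CNOC.Cl
Why: Weinreb amide formation through the acyl imidazole; activation of a simple α-alkyl acid with CDI passes through neither a ketene nor an oxazolone, so the (S) centre should be retained.

Step 2
Reactants: 4 4-hydroxy-6-methyl-2H-pyran-2-one; 3 (2S)-N-methoxy-N,2-dimethylbutanamide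
Product: 6 4-hydroxy-6-[(3S)-3-methyl-2-oxopentyl]-2H-pyran-2-one, via dilithium dianion 5 (not isolated)
Conditions: LiN(iPr)2 (LDA, 2.1 equiv), THF, −78 °C; then 3, −78 to 0 °C; 1 M HCl
Reagents that add atoms: none
Why: C-acylation of the pyranone dianion at its 6-methyl carbon by a Weinreb amide (Weinreb ketone synthesis); the chelated tetrahedral adduct lasts until the quench, so no ketone meets the strong base, and the hindered amide α-proton is too weakly acidic to be removed by the stabilised carbanion.

Step 3
Reactants: 6 4-hydroxy-6-[(3S)-3-methyl-2-oxopentyl]-2H-pyran-2-one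
Product: 7 4-(methoxymethoxy)-6-[(3S)-3-methyl-2-oxopentyl]-2H-pyran-2-one
Conditions: MOMCl (1.05 equiv), iPr2NEt (1.1 equiv), CH2Cl2, 0 °C
Reagents that add atoms: chloromethyl methyl ether, COCCl
Why: O-alkylation of a vinylogous acid: only the 4-hydroxyl (pKa about 5) is ionised by the amine, and the hard oxocarbenium-type electrophile should react at O4 to give the 4-alkoxy-2-pyranone.

Step 4
Reactants: 7 4-(methoxymethoxy)-6-[(3S)-3-methyl-2-oxopentyl]-2H-pyran-2-one
Product: 9 (2S)-1-[2,6-dihydroxy-4-(methoxymethoxy)phenyl]-2-methylbutan-1-one, via open-chain keto enoate 8 (not isolated)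
Conditions: Mg(OMe)2 (4 equiv), MeOH, reflux; then cold 0.5 M HCl to pH 4
Reagents that add atoms: none
Why: Proposed new method: methoxide from Mg(OMe)2 adds to the lactone carbonyl C2 of 7 and the C2–O1 bond breaks, helped by magnesium held between the side-chain enolate oxygen and the ring oxygen, to give the (2E)-3-(methoxymethoxy)-5,7-dioxo-2-enoate 8, in which ester carbon and diketone chain stay cis on the enol-ether double bond as they were in the ring. The C6 methylene of 8, flanked by both ketones, is the most acidic site, and its magnesium-chelated enolate attacks the ester carbon C1 in a 6-exo-trig Claisen (Dieckmann-type) closure, carbon onto acyl carbon, which forms the benzene ring bond between the acyl-bearing carbon and its hydroxylated neighbour (later chromene C8–C7); loss of methoxide and enolisation give the phenol, so that the former lactone carbonyl oxygen and the former ring oxygen end as the two hydroxyls ortho to the acyl group and the MOM-bearing oxygen ends para. The closest known reaction type is the Mg(OMe)2-induced conversion of 6-(2-oxoalkyl)-4-hydroxy-2-pyranones and of 3,5,7-trioxo esters into acylphloroglucinols; what is new is the alkylated 4-oxygen. No stereocentre is formed, and the existing one lies α to a carbonyl that is already part of an enolised, chelated 1,3-diketone and afterwards of a phenolate-conjugated aryl ketone, so a second deprotonation there is not expected. The step needs Claisen instead of aldol closure and attack of methoxide at C2 instead of exchange at C4: the first should follow because C2 of 8 is a vinylic enol-ether carbon of low nucleophilicity while C7 is tied up in the magnesium diketonate, the second because magnesium activates the lactone carbonyl and keeps free methoxide scarce.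

Step 5
Reactants: 9 (2S)-1-[2,6-dihydroxy-4-(methoxymethoxy)phenyl]-2-methylbutan-1-one; 10 3-methylbut-2-enal (prenal, 1.2 equiv)
Product: 12 (2S)-1-[7-hydroxy-5-(methoxymethoxy)-2,2-dimethyl-2H-chromen-8-yl]-2-methylbutan-1-one, via dienone 11 (not isolated)
Conditions: ethylenediammonium diacetate (EDDA, 0.2 equiv), toluene, 110 °C
Reagents that add atoms: none
Why: Knoevenagel-type condensation of the enal at one of the two equivalent ring C–H positions gives the ortho-quinone methide 11, and its oxa-6π electrocyclisation closes the pyran ring; only the free hydroxyl next to the acyl group can become the quinone-methide oxygen because the para oxygen is blocked as its MOM ether.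

Step 6
Reactants: 12 (2S)-1-[7-hydroxy-5-(methoxymethoxy)-2,2-dimethyl-2H-chromen-8-yl]-2-methylbutan-1-one
Product: 13 (2S)-1-(5,7-dihydroxy-2,2-dimethyl-2H-chromen-8-yl)-2-methylbutan-1-one
Conditions: HCl (1.25 M in MeOH), rt to 40 °C
Reagents that add atoms: none
Why: Acid-catalysed transacetalisation (MOM ether cleavage) passes the methoxymethyl group to methanol as dimethoxymethane, while the chromene double bond, deactivated by the acyl group on the same ring, and the chelated aryl ketone should tolerate dilute methanolic HCl.

Step 7
Reactants: 14 methyl 3-oxopentanoate; 15 N-methoxy-N-methylpropanamide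
Product: 17 methyl 4-methyl-3,5-dioxoheptanoate, via dilithium dianion 16 (not isolated)
Conditions: LiN(iPr)2 (LDA, 2.1 equiv), THF, 0 °C; then 15, −78 to 0 °C; 1 M HCl
Reagents that add atoms: none
Why: γ-Acylation of a β-keto ester dianion at its more reactive γ-carbon by a Weinreb amide (Weinreb ketone synthesis), the tetrahedral adduct protecting the new ketone until the quench.

Step 8
Reactants: 17 methyl 4-methyl-3,5-dioxoheptanoate
Product: 18 6-ethyl-4-hydroxy-5-methyl-2H-pyran-2-one
Conditions: DBU (1.5 equiv), toluene, reflux; then 1 M HCl
Reagents that add atoms: none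
Why: Base-mediated lactonisation of a 3,5-dioxo ester: the C5 enolate oxygen attacks the ester carbon (6-exo-trig) with loss of methanol, the standard closure to 4-hydroxy-2-pyranones, which also removes the labile C4 centre of 17.

Step 9
Reactants: 18 6-ethyl-4-hydroxy-5-methyl-2H-pyran-2-one; 19 dimethyl(methylidene)ammonium iodide (Eschenmoser's salt)
Product: 20 3-[(dimethylamino)methyl]-6-ethyl-4-hydroxy-5-methyl-2H-pyran-2-one
Conditions: Et3N (1.1 equiv), CH2Cl2, 0 °C to rt
Reagents that add atoms: none
Why: Mannich reaction at C3, the only enolic C–H of the 4-hydroxy-2-pyranone; the preformed iminium salt avoids free formaldehyde and so the methylene-bis-pyranone.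

Step 10
Reactants: 13 (2S)-1-(5,7-dihydroxy-2,2-dimethyl-2H-chromen-8-yl)-2-methylbutan-1-one; 20 3-[(dimethylamino)methyl]-6-ethyl-4-hydroxy-5-methyl-2H-pyran-2-one (1.2 equiv)
Product: 22 6-ethyl-4-hydroxy-3-({5,7-dihydroxy-2,2-dimethyl-8-[(2S)-2-methylbutanoyl]-2H-chromen-6-yl}methyl)-5-methyl-2H-pyran-2-one, via methylidene pyrandione 21 (not isolated)
Conditions: 1,4-dioxane, 80 °C, N2 stream
Reagents that add atoms: none
Why: Thermal loss of dimethylamine from the zwitterionic Mannich base gives the 3-methylidene-pyran-2,4-dione 21, which is trapped by the only free ring C–H of 13 (C6, between two hydroxyls) in a Michael/Friedel–Crafts alkylation, the usual way to the methylene bridge of phloroglucinol–pyranone natural products.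

**Compound list**

1 | (2S)-2-methylbutanoic acid | CC[C@H](C)C(=O)O | starting material
2 | (2S)-1-(1H-imidazol-1-yl)-2-methylbutan-1-one | CC[C@H](C)C(=O)n1ccnc1 | intermediate (not isolated)
3 | (2S)-N-methoxy-N,2-dimethylbutanamide | CC[C@H](C)C(=O)N(C)OC | intermediate
4 | 4-hydroxy-6-methyl-2H-pyran-2-one | Cc1cc(O)cc(=O)o1 | starting material
5 | dilithium salt of the O4,6-methyl dianion of 4 | [Li+].[Li+].[CH2-]c1cc([O-])cc(=O)o1 | intermediate (not isolated)
6 | 4-hydroxy-6-[(3S)-3-methyl-2-oxopentyl]-2H-pyran-2-one | CC[C@H](C)C(=O)Cc1cc(O)cc(=O)o1 | intermediate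
7 | 4-(methoxymethoxy)-6-[(3S)-3-methyl-2-oxopentyl]-2H-pyran-2-one | CC[C@H](C)C(=O)Cc1cc(OCOC)cc(=O)o1 | intermediate
8 | methyl (2E,8S)-3-(methoxymethoxy)-8-methyl-5,7-dioxodec-2-enoate (present as its magnesium enolate) | CC[C@H](C)C(=O)CC(=O)C/C(OCOC)=C\C(=O)OC | intermediate (not isolated)
9 | (2S)-1-[2,6-dihydroxy-4-(methoxymethoxy)phenyl]-2-methylbutan-1-one | CC[C@H](C)C(=O)c1c(O)cc(OCOC)cc1O | intermediate
10 | 3-methylbut-2-enal | CC(C)=CC=O | starting material
11 | (6Z)-3-hydroxy-5-(methoxymethoxy)-2-[(2S)-2-methylbutanoyl]-6-(3-methylbut-2-en-1-ylidene)cyclohexa-2,4-dien-1-one | CC[C@H](C)C(=O)C1=C(O)C=C(OCOC)/C(=C/C=C(C)C)C1=O | intermediate (not isolated)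
12 | (2S)-1-[7-hydroxy-5-(methoxymethoxy)-2,2-dimethyl-2H-chromen-8-yl]-2-methylbutan-1-one | CC[C@H](C)C(=O)c1c(O)cc(OCOC)c2C=CC(C)(C)Oc12 | intermediate
13 | (2S)-1-(5,7-dihydroxy-2,2-dimethyl-2H-chromen-8-yl)-2-methylbutan-1-one | CC[C@H](C)C(=O)c1c(O)cc(O)c2C=CC(C)(C)Oc12 | intermediate
14 | methyl 3-oxopentanoate | CCC(=O)CC(=O)OC | starting material
15 | N-methoxy-N-methylpropanamide | CCC(=O)N(C)OC | starting material
16 | dilithium salt of the α,γ-dianion of 14 | [Li+].[Li+].C[CH-]C([O-])=CC(=O)OC | intermediate (not isolated)
17 | methyl 4-methyl-3,5-dioxoheptanoate (racemic at C4) | CCC(=O)C(C)C(=O)CC(=O)OC | intermediate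
18 | 6-ethyl-4-hydroxy-5-methyl-2H-pyran-2-one | CCc1oc(=O)cc(O)c1C | intermediate
19 | dimethyl(methylidene)ammonium iodide | C=[N+](C)C.[I-] | starting material
20 | 3-[(dimethylamino)methyl]-6-ethyl-4-hydroxy-5-methyl-2H-pyran-2-one | CCc1oc(=O)c(CN(C)C)c(O)c1C | intermediate
21 | 6-ethyl-5-methyl-3-methylidene-2H-pyran-2,4(3H)-dione | CCC1=C(C)C(=O)C(=C)C(=O)O1 | intermediate (not isolated)
22 | 6-ethyl-4-hydroxy-3-({5,7-dihydroxy-2,2-dimethyl-8-[(2S)-2-methylbutanoyl]-2H-chromen-6-yl}methyl)-5-methyl-2H-pyran-2-one | CCc1oc(=O)c(Cc2c(O)c3c(c(C(=O)[C@@H](C)CC)c2O)OC(C)(C)C=C3)c(O)c1C | target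

**Step count**

Total: 10 steps. Longest linear sequence: 7 steps (steps 1 to 6, then step 10). The pyranone branch (steps 7 to 9) joins at step 10.

**Steps most likely to fail**

Step 4. Methoxide may exchange the methoxymethoxy group for methoxy by addition–elimination at C4 of the pyranone or of the open-chain enol ether, or the enolised pyranone may resist ring opening. The fallback sets out from 6 and moves the differentiation of the oxygens to after the ring exchange. The unprotected 4-hydroxy-pyranone 6 is treated with Mg(OMe)2 in refluxing methanol, the known ring-opening and Claisen closure of this substrate class, to give (2S)-2-methyl-1-(2,4,6-trihydroxyphenyl)butan-1-one F1. Its para hydroxyl, the most acidic one and the only one that is never hydrogen-bonded to the ketone, is then methoxymethylated with one equivalent of MOMCl and iPr2NEt in CH2Cl2 at 0 °C, which returns to 9.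

Step 10. The transient methylidene dione may condense with itself, or retro-Mannich cleavage may release free pyranone that captures it, so that the bridge forms between two pyranones. The fallback sets out from 13 and reverses the roles of the partners. Aminomethylation of the single free ring position of 13 with dimethyl(methylidene)ammonium iodide and Et3N gives (2S)-1-{6-[(dimethylamino)methyl]-5,7-dihydroxy-2,2-dimethyl-2H-chromen-8-yl}-2-methylbutan-1-one F2. Heating F2 with pyranone 18 in dioxane lets nucleophilic C3 of 18 replace dimethylamine by elimination–addition, which arrives at 22.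

Step 5. A second annulation at the remaining ring C–H onto the remaining hydroxyl may consume product, or condensation may be sluggish because both hydroxyls are hydrogen-bonded to the ketone. The fallback sets out from 9 and separates C–C bond formation from ring closure. C-prenylation with prenyl bromide in aqueous KOH at 0 °C gives (2S)-1-[2,6-dihydroxy-4-(methoxymethoxy)-3-(3-methylbut-2-en-1-yl)phenyl]-2-methylbutan-1-one F3. Dehydrogenative cyclisation of F3 with DDQ in benzene at rt, which can only close on the free hydroxyl beside the prenyl group, returns to 12.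

**Further compounds**

F1 | step 4 | (2S)-2-methyl-1-(2,4,6-trihydroxyphenyl)butan-1-one | CC[C@H](C)C(=O)c1c(O)cc(O)cc1O
F2 | step 10 | (2S)-1-{6-[(dimethylamino)methyl]-5,7-dihydroxy-2,2-dimethyl-2H-chromen-8-yl}-2-methylbutan-1-one | CC[C@H](C)C(=O)c1c(O)c(CN(C)C)c(O)c2C=CC(C)(C)Oc12
F3 | step 5 | (2S)-1-[2,6-dihydroxy-4-(methoxymethoxy)-3-(3-methylbut-2-en-1-yl)phenyl]-2-methylbutan-1-one | CC[C@H](C)C(=O)c1c(O)cc(OCOC)c(CC=C(C)C)c1O
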